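**Plan**

Ring A numbering: C1 (ester carbon), C2 (O-prenyl), C3–H, C4 (CH3), C5–H, C6 (O–ring B).
Retrosynthesis: the ester is taken back to an aldehyde diethyl acetal and the prenyl ether to a phenol. Ring A is then cut at C1–C2 and C5–C6 (C2–C3 is re-formed in the same event), giving 3-methylcyclobutenone and the ynol ether ArO–C≡C–CH(OEt)2. The ynol ether is cut at C(sp)–CH(OEt)2 and at the ring B O–C(sp) bond.
Enabling feature: ring A is a 1,3-dioxygenated arene whose carbon substituent at C1 lies between C2–O and C6–OAr, with the methyl at C4 para to C1. This is the pattern that the vinylketene O=C=CH–C(CH3)=CH2 and an ynol ether RC≡C–OAr assemble, and ring B arrives on the ynol ether oxygen.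
Forward: the ring B aldehyde is taken to the ynol ether acetal (steps 1–4) and propyne to 3-methylcyclobutenone (steps 5–6). The benzannulation closes ring A, the only ring made, with the diaryl ether in place (step 7). Acid unmasking, prenylation, oxidation and methylation finish (steps 8–11).
Stereochemistry: the target has no stereocentre and no stereogenic double bond, so nothing has to be set.

Key step: step 7

Remark: 2-hydroxy-3,5-dimethoxybenzaldehyde and diethyl phenyl orthoformate are assumed purchasable; the phenyl orthoformate is preferred to triethyl orthoformate because phenoxide leaves at or below room temperature.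

**Route**

Step 1
Reactants: 1 2-hydroxy-3,5-dimethoxybenzaldehyde
Product: 2 2-(hydroxymethyl)-4,6-dimethoxyphenol
Conditions: NaBH4, MeOH, 0 °C; aq. NH4Cl
Reagents that add atoms: none
Why: Borohydride reduction of the aldehyde; the phenoxide formed in situ does not interfere and no other reducible group is present.

Step 2
Reactants: 2 2-(hydroxymethyl)-4,6-dimethoxyphenol
Product: 3 2-({[tert-butyl(dimethyl)silyl]oxy}methyl)-4,6-dimethoxyphenol
Conditions: TBSCl (1.05 equiv), imidazole, CH2Cl2, 0 °C
Reagents that add atoms: tert-butyldimethylsilyl chloride, CC(C)(C)[Si](C)(C)Cl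
Why: Silyl ether formation; the primary benzylic hydroxyl should be silylated faster than the phenol, which is flanked by two ortho substituents, so one equivalent of silyl chloride should stop at the mono-ether.

Step 3
Reactants: 3 2-({[tert-butyl(dimethyl)silyl]oxy}methyl)-4,6-dimethoxyphenol; 4 trichloroethylene
Product: 5 tert-butyl{[2-{[(E)-1,2-dichloroethenyl]oxy}-3,5-dimethoxyphenyl]methoxy}dimethylsilane (the (E)-1,2-dichlorovinyl ether of phenol 3)
Conditions: K2CO3, DMF, 70 °C
Reagents that add atoms: none
Why: Formal nucleophilic vinylic substitution of trichloroethylene by the phenoxide, the standard entry to aryl 1,2-dichlorovinyl ethers; the (E) geometry expected is erased in step 4 and the silyl ether tolerates carbonate in DMF.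

Step 4
Reactants: 5 the (E)-1,2-dichlorovinyl ether; 6 diethyl phenyl orthoformate [(diethoxymethoxy)benzene]
Product: 10 tert-butyl({2-[(3,3-diethoxyprop-1-yn-1-yl)oxy]-3,5-dimethoxyphenyl}methoxy)dimethylsilane, via chloroethynyl aryl ether 7 (not isolated), via lithium aryloxyacetylide 8 (not isolated), via bromomagnesium aryloxyacetylide 9 (not isolated)
Conditions: n-BuLi (2.2 equiv), THF, −78 → −40 °C; MgBr2·OEt2; then 6, −40 °C → rt; aq. NaHCO3
Reagents that add atoms: none
Why: Deprotonation with loss of LiCl gives chloroalkyne 7, chlorine–lithium exchange gives acetylide 8, and after transmetalation the alkynylmagnesium 9 displaces phenoxide from the orthoformate (Bodroux–Chichibabin acetal synthesis), the silyl and methyl ethers being inert at these temperatures.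

Step 5
Reactants: 11 propyne; 12 trichloroacetyl chloride
Product: 14 4,4-dichloro-3-methylcyclobut-2-en-1-one, via dichloroketene 13 (not isolated)
Conditions: Zn–Cu couple, Et2O/DME, 0 °C → rt (excess propyne, dry-ice condenser)
Reagents that add atoms: none
Why: Zinc dechlorination of 12 releases dichloroketene 13, whose [2+2] cycloaddition joins the ketene carbonyl carbon to the unsubstituted alkyne carbon so that the methyl sits at C3, DME binding ZnCl2 so that the adduct is not isomerised.

Step 6
Reactants: 14 4,4-dichloro-3-methylcyclobut-2-en-1-one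
Product: 15 3-methylcyclobut-2-en-1-one
Conditions: Zn dust, AcOH, TMEDA, EtOH, 0 °C
Reagents that add atoms: none
Why: Zinc–acetic acid reduction of the α,α-dichloro ketone through zinc enolates removes both chlorines, TMEDA buffering the medium so that the strained enone is neither opened nor solvolysed; the volatile product is kept as a toluene solution.

Step 7
Reactants: 10 the ring B ynol ether acetal; 15 3-methylcyclobut-2-en-1-one
Product: 20 2-(diethoxymethyl)-3-[2-({[tert-butyl(dimethyl)silyl]oxy}methyl)-4,6-dimethoxyphenoxy]-5-methylphenol, via vinylketene 16 (not isolated), via isopropenylcyclobutenone adduct 17 (not isolated), via dienylketene 18 (not isolated), via cyclohexadienone 19 (not isolated)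
Conditions: toluene, 80 °C (15 added slowly, 1.5 equiv), then 110 °C
Reagents that add atoms: none
Why: At 80 °C cyclobutenone 15 opens reversibly (conrotatory 4π) to vinylketene 16; the acetal-bearing, nucleophilic carbon of the ynol ether bonds to the ketene carbonyl carbon and the aryloxy-bearing carbon to the ketene α-carbon, a [2+2] that forms C1–C2 and C5–C6 and gives cyclobutenone 17. Reversible 4π opening of 17 feeds dienylketene 18 (only the isomer with ketene and isopropenyl cis reacts on), whose thermal disrotatory 6π electrocyclisation forms C2–C3 and closes ring A as cyclohexadienone 19, which enolises to phenol 20. The closest known reaction type is the Danheiser benzannulation of cyclobutenones with alkoxy- and siloxyalkynes, of which an aryloxyalkyne is a further ynol ether member. No stereocentre results, since the single sp3 centre of 17 is destroyed on ring opening. The one selectivity needed is the orientation of the [2+2], secured by the ynol ether polarisation and helped by the two ortho substituents of ring B, which twist the aryl ring out of conjugation and leave the oxygen lone pair to the alkyne; a [4+2] capture of 16 with the same polarity would give the same phenol. The aryl ynol ether has no β-hydrogen for a retro-ene fragmentation, so it should tolerate the temperature.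

Step 8
Reactants: 20 the ring A phenol acetal
Product: 21 2-hydroxy-6-[2-(hydroxymethyl)-4,6-dimethoxyphenoxy]-4-methylbenzaldehyde
Conditions: 1 M HCl, THF, rt
Reagents that add atoms: water, O
Why: Acid-catalysed hydrolysis of the acetal (accelerated by the ortho hydroxyl) and of the primary silyl ether in one operation, placed before the acid-sensitive prenyl ether exists; the diaryl and methyl ethers are inert.

Step 9
Reactants: 21 2-hydroxy-6-[2-(hydroxymethyl)-4,6-dimethoxyphenoxy]-4-methylbenzaldehyde
Product: 22 2-[2-(hydroxymethyl)-4,6-dimethoxyphenoxy]-4-methyl-6-[(3-methylbut-2-en-1-yl)oxy]benzaldehyde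
Conditions: prenyl bromide, K2CO3, DMF, rt
Reagents that add atoms: prenyl bromide (1-bromo-3-methylbut-2-ene), CC(C)=CCBr
Why: Williamson etherification; carbonate ionises only the salicylaldehyde hydroxyl, so the allylic bromide alkylates that oxygen and leaves the benzylic alcohol untouched.

Step 10
Reactants: 22 the prenyl ether aldehyde
Product: 23 2-[2-(hydroxymethyl)-4,6-dimethoxyphenoxy]-4-methyl-6-[(3-methylbut-2-en-1-yl)oxy]benzoic acid
Conditions: NaClO2, NaH2PO4, 2-methyl-2-butene (large excess), t-BuOH/THF/H2O, 0 °C → rt
Reagents that add atoms: sodium chlorite, [Na+].[O-]Cl=O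
Why: Pinnick (Lindgren) oxidation converts the aldehyde to the acid without touching the primary alcohol, the excess 2-methyl-2-butene consuming hypochlorous acid before it can chlorinate the prenyl alkene or the electron-rich rings.

Step 11
Reactants: 23 the benzoic acid
Product: 24 methyl 2-[2-(hydroxymethyl)-4,6-dimethoxyphenoxy]-4-methyl-6-[(3-methylbut-2-en-1-yl)oxy]benzoate (CNP0573678.0)
Conditions: MeI, K2CO3, DMF, rt
Reagents that add atoms: iodomethane, CI
Why: SN2 alkylation of the carboxylate by iodomethane esterifies the hindered 2,6-disubstituted acid at oxygen, where shielding of the carbonyl does not matter, and the neutral benzylic alcohol does not compete under carbonate base.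

**Compound list**

1 | 2-hydroxy-3,5-dimethoxybenzaldehyde | COc1cc(C=O)c(O)c(OC)c1 | starting material
2 | 2-(hydroxymethyl)-4,6-dimethoxyphenol | COc1cc(CO)c(O)c(OC)c1 | intermediate
3 | 2-({[tert-butyl(dimethyl)silyl]oxy}methyl)-4,6-dimethoxyphenol | COc1cc(CO[Si](C)(C)C(C)(C)C)c(O)c(OC)c1 | intermediate
4 | trichloroethylene | ClC=C(Cl)Cl | starting material
5 | tert-butyl{[2-{[(E)-1,2-dichloroethenyl]oxy}-3,5-dimethoxyphenyl]methoxy}dimethylsilane | Cl/C=C(/Cl)Oc1c(CO[Si](C)(C)C(C)(C)C)cc(OC)cc1OC | intermediate
6 | diethyl phenyl orthoformate, (diethoxymethoxy)benzene | CCOC(OCC)Oc1ccccc1 | starting material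
7 | tert-butyl({2-[(chloroethynyl)oxy]-3,5-dimethoxyphenyl}methoxy)dimethylsilane | ClC#COc1c(CO[Si](C)(C)C(C)(C)C)cc(OC)cc1OC | intermediate (not isolated)
8 | lithium acetylide of the ring B ethynyl ether | [Li]C#COc1c(CO[Si](C)(C)C(C)(C)C)cc(OC)cc1OC | intermediate (not isolated)
9 | bromomagnesium acetylide of the ring B ethynyl ether | Br[Mg]C#COc1c(CO[Si](C)(C)C(C)(C)C)cc(OC)cc1OC | intermediate (not isolated)
10 | tert-butyl({2-[(3,3-diethoxyprop-1-yn-1-yl)oxy]-3,5-dimethoxyphenyl}methoxy)dimethylsilane | CCOC(OCC)C#COc1c(CO[Si](C)(C)C(C)(C)C)cc(OC)cc1OC | intermediate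
11 | propyne | CC#C | starting material
12 | trichloroacetyl chloride | ClC(=O)C(Cl)(Cl)Cl | starting material
13 | dichloroketene | O=C=C(Cl)Cl | intermediate (not isolated)
14 | 4,4-dichloro-3-methylcyclobut-2-en-1-one | CC1=CC(=O)C1(Cl)Cl | intermediate
15 | 3-methylcyclobut-2-en-1-one | CC1=CC(=O)C1 | intermediate
16 | 3-methylbuta-1,3-dien-1-one (vinylketene) | CC(=C)C=C=O | intermediate (not isolated)
17 | 2-(diethoxymethyl)-3-(ring B aryloxy)-4-(prop-1-en-2-yl)cyclobut-2-en-1-one, racemic | CCOC(OCC)C1=C(Oc2c(CO[Si](C)(C)C(C)(C)C)cc(OC)cc2OC)C(C(C)=C)C1=O | intermediate (not isolated)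
18 | 2-(diethoxymethyl)-3-(ring B aryloxy)-5-methylhexa-1,3,5-trien-1-one, ketene and isopropenyl cis | CCOC(OCC)C(=C=O)/C(Oc1c(CO[Si](C)(C)C(C)(C)C)cc(OC)cc1OC)=C\C(C)=C | intermediate (not isolated)
19 | 2-(diethoxymethyl)-3-(ring B aryloxy)-5-methylcyclohexa-2,4-dien-1-one | CCOC(OCC)C1=C(Oc2c(CO[Si](C)(C)C(C)(C)C)cc(OC)cc2OC)C=C(C)CC1=O | intermediate (not isolated)
20 | 2-(diethoxymethyl)-3-[2-({[tert-butyl(dimethyl)silyl]oxy}methyl)-4,6-dimethoxyphenoxy]-5-methylphenol | CCOC(OCC)c1c(O)cc(C)cc1Oc1c(CO[Si](C)(C)C(C)(C)C)cc(OC)cc1OC | intermediate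
21 | 2-hydroxy-6-[2-(hydroxymethyl)-4,6-dimethoxyphenoxy]-4-methylbenzaldehyde | O=Cc1c(O)cc(C)cc1Oc1c(CO)cc(OC)cc1OC | intermediate
22 | 2-[2-(hydroxymethyl)-4,6-dimethoxyphenoxy]-4-methyl-6-[(3-methylbut-2-en-1-yl)oxy]benzaldehyde | O=Cc1c(OCC=C(C)C)cc(C)cc1Oc1c(CO)cc(OC)cc1OC | intermediate
23 | 2-[2-(hydroxymethyl)-4,6-dimethoxyphenoxy]-4-methyl-6-[(3-methylbut-2-en-1-yl)oxy]benzoic acid | OC(=O)c1c(OCC=C(C)C)cc(C)cc1Oc1c(CO)cc(OC)cc1OC | intermediate
24 | methyl 2-[2-(hydroxymethyl)-4,6-dimethoxyphenoxy]-4-methyl-6-[(3-methylbut-2-en-1-yl)oxy]benzoate | COC(=O)c1c(OCC=C(C)C)cc(C)cc1Oc1c(CO)cc(OC)cc1OC | target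

**Count and risks**

Total step count: 11. Longest linear sequence: 9 steps (1, 2, 3, 4, 7, 8, 9, 10, 11).

Step 7. What may go wrong is slow capture of the vinylketene by an ynol ether that the acetal and the aryloxy group deactivate. Ketene oligomerisation, acylation of the product phenol by surplus ketene, or thermal loss of ethanol from the o-hydroxyaryl acetal could then take over at 80–110 °C. Acylation alone would be reversed by brief K2CO3/MeOH treatment of the crude. The fallback keeps the disconnection but makes the same ketene photochemically at room temperature; it sets out from 10 and comes back at 20. Purchased 3-methylbut-3-en-2-one is trifluoroacetylated (LiHMDS, CF3CO2CH2CF3, THF, −78 °C) to 1,1,1-trifluoro-5-methylhex-5-ene-2,4-dione F1, which is not isolated. Detrifluoroacetylative diazo transfer (MsN3, Et3N, H2O, MeCN) then gives 1-diazo-3-methylbut-3-en-2-one F2. Irradiation of F2 with 10 (CH2Cl2, rt, Pyrex-filtered medium-pressure mercury lamp) should trigger a photochemical Wolff rearrangement to vinylketene 16, formed slowly in the presence of all the alkyne. The [2+2] adduct 17 then goes on, under continued irradiation or gentle warming, through 18 and 19 to 20.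

Step 4. What may go wrong is failure of the acetylide to displace phenoxide from the orthoformate, with protonation to the terminal ynol ether on work-up, or MgBr2-promoted hydration of the ynol ether. The fallback forms the O–C bond on an alkene that already carries the acetal; it sets out from 3 and comes back at 10. 2,2-Diethoxyacetaldehyde is converted by Ramirez olefination (CBr4, PPh3, Et3N, CH2Cl2, 0 °C) into 1,1-dibromo-3,3-diethoxyprop-1-ene F3. Copper-catalysed coupling of F3 with phenol 3 (CuI, 2,2'-bipyridine, K3PO4, toluene, 110 °C) should replace the bromide trans to the acetal and give tert-butyl{[2-{[(Z)-1-bromo-3,3-diethoxyprop-1-en-1-yl]oxy}-3,5-dimethoxyphenyl]methoxy}dimethylsilane F4. Anti elimination of HBr from F4 (KOtBu, dioxane, rt) then gives 10.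

Step 10. What may go wrong is electrophilic chlorination of the prenyl double bond or of the dimethoxy ring B by hypochlorous acid that escapes the scavenger, together with slow oxidation of the doubly ortho-substituted aldehyde. The fallback avoids chlorine oxidants and the free acid; it sets out from 22 and comes back at 24, so step 11 is skipped and no new compound is made. It is an N-heterocyclic carbene catalysed oxidative esterification (1,4-dimethyl-1,2,4-triazolium iodide cat., DBU, 3,3',5,5'-tetra-tert-butyldiphenoquinone 1 equiv, MeOH/THF, rt). The Breslow intermediate of 22 is oxidised by the quinone to an acyl azolium, which methanol intercepts; the quinone does not oxidise the benzylic alcohol.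

**Further compounds**

F1 | step 7 | 1,1,1-trifluoro-5-methylhex-5-ene-2,4-dione | CC(=C)C(=O)CC(=O)C(F)(F)F
F2 | step 7 | 1-diazo-3-methylbut-3-en-2-one | CC(=C)C(=O)C=[N+]=[N-]
F3 | step 4 | 1,1-dibromo-3,3-diethoxyprop-1-ene | CCOC(OCC)C=C(Br)Br
F4 | step 4 | tert-butyl{[2-{[(Z)-1-bromo-3,3-diethoxyprop-1-en-1-yl]oxy}-3,5-dimethoxyphenyl]methoxy}dimethylsilane | CCOC(OCC)/C=C(\Br)Oc1c(CO[Si](C)(C)C(C)(C)C)cc(OC)cc1OC
F0 | step 10 | none | none
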